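## The problem

Positions are cited in germacrane numbering: ring C1–C10, lactone carbons C11–C13 on C7, C14 on C10, C15 on C4. The target 35 is a ten-membered carbocycle trans-fused across C7–C8 to an α-methylene-γ-butyrolactone whose oxygen sits on C8. C10 carries a free hydroxymethyl group (C14), and C4 a hydroxymethyl group (C15) esterified with 2-hydroxy-2-methylpropanoic acid. The ring holds two trisubstituted alkenes of opposite ring geometry: at C1=C10 the two ring bonds are cis (E by the CIP rules, because C14 outranks C9), at C4=C5 they are trans (Z by the CIP rules). Neither can be corrected once the medium ring exists. The only stereocenters, C7 (R) and C8 (S), are adjacent and anti. They can be set together in an open chain by one enantioselective and one stereospecific reaction, but they cannot steer either alkene geometry. The α-methylene lactone (conjugate acceptor), the tertiary-hydroxy ester (base, acyl transfer) and the cyclodeca-1,5-diene (transannular cyclisation with acid, Cope rearrangement on heating) rule out rough treatment late in the route, and the two primary allylic oxygens at C14 and C15 must stay distinguishable to the last step. The feature that opens the structure is the C2–C3–C4 segment. C4 is an sp2 carbon flanked by the C15 oxygen, so it can be the iodine-bearing carbon of a 2-iodoallyl ether made from a propargylic ether. C3 is a primary sp3 carbon that can be reached as an alkylborane from a terminal C2=C3 alkene. The ring can therefore be closed at C3–C4 by sp3–sp2 cross-coupling with both alkene geometries already fixed.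

## Retrosynthesis

**Ester and silyl groups (35 to 30 and 33).** The C15–O acyl bond and the last two silyl groups are removed first, leading from 35 through silyl-protected ester 34 to allylic alcohol 30 and the O-silylated acid 33 (from 31). The hydroxy ester and the free C14 hydroxyl would not survive enolate or oxidation chemistry, so they appear last. The forward reaction only has to acylate one primary allylic alcohol while C14 is still a TBDPS ether.

**Exocyclic methylene (30 to 26).** The C11=C13 bond is cut next, so that 29 (and 30 after PMB removal) comes from the saturated lactone 26 by enolate aminomethylation and elimination. Carrying the methylene through the ring closure would give 9-BBN a second reactive 1,1-disubstituted alkene; a saturated C11 avoids that at the cost of one late operation. The reaction asked for is a lactone enolate alkylation with no stereochemical demand.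

**Lactone C12–O bond (26 to 23).** Lactone 26 is opened to the 1,4-diol 24 and its bis-silyl ether 23. A lactone would not survive the hydride reductions needed earlier at C9 and C14, whereas two TBS ethers do. The forward step must oxidise a primary alcohol beside a secondary one, which the oxoammonium/lactol pathway does.

**Ring bond C3–C4 (23 to 21).** This is the key cut, to the acyclic diene vinyl iodide 21. Cutting here, and not at an alkene or at C6–C7, keeps both alkenes and both stereocenters out of the ring-forming event. The precursor is an open chain whose geometry and configuration can be checked before cyclisation. The forward reaction must hydroborate only C2=C3 and then cyclise faster than it oligomerises.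

**Diene unit (21 to 14, 15 and 18).** The C1=C10 double bond is cut by Horner–Wadsworth–Emmons logic to phosphonate 17 and acrolein 18; ester 19 is reduced to 20 and silylated to 21. The C9–C10 bond is then cut to the primary alcohol 14 (as its triflate 16) and triethyl phosphonoacetate 15. An α-substituted phosphonoacetate places the ester trans to the vinyl group, which is exactly the ring-cis arrangement of C9 and C2. A Wittig reaction on a C10 ketone would not control this. The alkylation has to succeed at a β-branched, β-oxygenated primary carbon, hence the triflate.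

**Oxygen pattern at C8, C9, C12 (14 to 9).** Alcohol 14 is traced through pivalate 13, diol 12 and pivalate 10 to the vinyl diol 9. The C12 oxygen comes from hydroboration of a C7 vinyl group, the two secondary/primary hydroxyls are silylated together, and the pivalate keeps C9 apart from C12. Each forward step is a routine chemoselective operation.

**C7–C11 bond and the two stereocenters (9 to 7).** Diol 9 arises by opening the cis-epoxy alcohol 8 at C7 with a vinyl nucleophile, and 8 by asymmetric epoxidation of the Z-allylic alcohol 7. A cis-epoxide opened with inversion at C7 gives the anti C7/C8 relationship of the trans-lactone; the E-alcohol would give the wrong diastereomer. The epoxidation sets both centers in one step, and the opening must be regioselective for the carbon remote from the hydroxymethyl group.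

**Vinyl iodide and chain assembly (7 to 1 and 3).** The C4–I bond is traced to the alkyne of enynol 5 by syn hydrostannation and iodination. The C5–C6 bond is cut to the PMB ether 2 of propargyl alcohol 1 and the allylic chloride 4 of (Z)-butenediol 3. Hydrometalation is placed early, on an achiral alcohol, so that any regioisomer is removed before the stereocenters are made.

## Roads not taken

**Alternative 1:** The cut is C6–C7. In the forward sense MeAlCl2 ionises the C6 allylic phosphate of the open-chain allylsilane A1; C7 of the 2-(silyloxymethyl)allylsilane attacks C6, and loss of silicon releases the C11=C13 methylene, giving the ten-membered triene ester A2.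
- Merits: ring, C7 stereocenter and exocyclic methylene arise in one step, and the late methylenation sequence of the chosen plan is saved. In step economy at the end this road is ahead.
- Weak points: the allyl cation is delocalised over C4–C6, so attack at C4 (an eight-membered ring with a quaternary carbon) and loss of the C4=C5 geometry are both open. C7 is created relative to C8 through a flexible medium-ring transition state whose facial preference is unknown. Elimination competes with a slow ten-membered cation–olefin closure.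
- Comparison: the chosen plan sets C7 and C8 in the open chain and asks the ring closure to create neither a stereocenter nor an alkene. It accepts a saturated C7 side chain and the extra methylenation step.

**Alternative 2:** The cut is a ring expansion: C5–C10 is bonded in a cyclohexane and C2–C3 is formed by a [3,3] shift. The potassium alkoxide (KH, 18-crown-6) of the cis-1,2-dialkenylcyclohexanol A3 rearranges, and the C4=C5 enolate is trapped with PhNTf2 to give the enol triflate A4.
- Merits: the ten-membered ring comes from a six-membered one, so there is no end-to-end entropy penalty, and the charge-accelerated rearrangement is normally efficient. In reliability of medium-ring formation this road is probably better than a ten-membered cross-coupling.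
- Weak points: A3 needs four defined stereocenters, including a quaternary C10 next to a tertiary carbinol, for a target that has two. The alkene geometries depend on a chair-versus-boat preference of a crowded cis-dialkenyl system. The enolate bears a β-silyloxy group at C15 and can eliminate before it is trapped. The C5 triflate must later be removed reductively.
- Comparison: the chosen plan has a short acyclic precursor synthesis with no stereocenters made only to be destroyed and no extra functional group to delete.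

**Alternative 3:** The cut is the C1=C10 double bond. With LiCl and DBU at high dilution the C10 phosphonoacetate carbanion of aldehyde A5 adds to C1 and eliminates phosphate, giving the ten-membered triene ester A6.
- Merits: the conditions are mild and tolerate the C7 2-propenyl unit, so the methylene is in place early. C14 arrives as an ester, already different from C15. Macrocyclic olefination is better precedented for strained rings than sp3–sp2 coupling at ring size ten, and the step count is equal or slightly lower.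
- Weak points: the ring closure must also deliver the ring-cis geometry at C1=C10 in a ring that already holds a trans alkene, so the outcome rests on conformation. Cyclodimerisation competes.
- Comparison: the chosen plan fixes both alkene geometries in open-chain intermediates that can be purified, and leaves the closure with no stereochemical task.

Key step: step 15

Remark: ring alkenes are described by their ring bonds (cis at C1=C10, trans at C4=C5); compound names carry the corresponding CIP letters, which are E and Z. Abbreviations in names: PMBO = (4-methoxyphenyl)methoxy; TBSO = tert-butyldimethylsilyloxy; TBDPSO = tert-butyldiphenylsilyloxy; TESO = triethylsilyloxy; 9-BBN-yl = 9-borabicyclo[3.3.1]nonan-9-yl.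

## Route

Step 1
Reactants: 1 prop-2-yn-1-ol
Product: 2 1-methoxy-4-[(prop-2-yn-1-yloxy)methyl]benzene
Conditions: NaH, PMBCl, Bu4NI (cat.), THF, 0 °C to rt
Reagents that add atoms: 4-methoxybenzyl chloride, COc1ccc(CCl)cc1
Why: Williamson ether synthesis; the alkoxide forms selectively because the O–H is far more acidic than the alkyne C–H under these conditions.

Step 2
Reactants: 3 (2Z)-but-2-ene-1,4-diol
Product: 4 (2Z)-4-chlorobut-2-en-1-ol
Conditions: SOCl2 (1 equiv), pyridine, Et2O, 0 °C, diol in excess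
Reagents that add atoms: thionyl chloride, O=S(Cl)Cl
Why: Chlorodehydroxylation through the allylic chlorosulfite, which chloride displaces in the presence of pyridine; excess diol limits dichloride formation and the Z alkene is not touched.

Step 3
Reactants: 2 1-methoxy-4-[(prop-2-yn-1-yloxy)methyl]benzene; 4 (2Z)-4-chlorobut-2-en-1-ol
Product: 5 (2Z)-7-(PMBO)hept-2-en-5-yn-1-ol
Conditions: CuI (10 mol %), Bu4NCl, K2CO3, DMF, rt
Reagents that add atoms: none
Why: Copper-catalysed alkynylation of a primary allylic chloride; the copper acetylide should substitute at the unsubstituted terminus with retention of the Z alkene, forming C5–C6 as a skipped enyne, and the free hydroxyl is tolerated.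

Step 4
Reactants: 5 (2Z)-7-(PMBO)hept-2-en-5-yn-1-ol
Product: 7 (2Z,5E)-6-iodo-7-(PMBO)hepta-2,5-dien-1-ol, via vinylstannane 6 (not isolated)
Conditions: Bu3SnH, PdCl2(PPh3)2 (2 mol %), THF, 0 °C; then I2, CH2Cl2, 0 °C
Reagents that add atoms: iodine, II
Why: Palladium-catalysed syn hydrostannation should place tin on the alkyne carbon next to the ether CH2 (C4) and hydrogen on C5, and iododestannylation proceeds with retention, so iodine ends trans to C6. Any distal regioisomer is removed here on a small achiral alcohol.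

Step 5
Reactants: 7 (2Z,5E)-6-iodo-7-(PMBO)hepta-2,5-dien-1-ol
Product: 8 [(2S,3R)-3-[(2E)-3-iodo-4-(PMBO)but-2-en-1-yl]oxiran-2-yl]methanol
Conditions: Ti(OiPr)4 (10 mol %), L-(+)-diethyl tartrate (12 mol %), t-BuOOH, 4 Å MS, CH2Cl2, −20 °C
Reagents that add atoms: tert-butyl hydroperoxide, CC(C)(C)OO
Why: Sharpless asymmetric epoxidation; the titanium–tartrate complex binds the allylic alcohol and L-(+)-tartrate delivers oxygen to the face that gives the (2S,3R) cis-epoxide, fixing C8 and preparing C7 for inversion. The iodoalkene is not an allylic alcohol and stays untouched.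

Step 6
Reactants: 8 [(2S,3R)-3-[(2E)-3-iodo-4-(PMBO)but-2-en-1-yl]oxiran-2-yl]methanol
Product: 9 (2R,3R,5E)-3-ethenyl-6-iodo-7-(PMBO)hept-5-ene-1,2-diol
Conditions: Et2Al(CH=CH2) (from CH2=CHMgBr and Et2AlCl, 3.5 equiv), toluene–CH2Cl2, −20 °C to rt; aq. KNaC4H4O6
Reagents that add atoms: vinylmagnesium bromide, C=C[Mg]Br
Why: Organoalane opening of a 2,3-epoxy alcohol at the carbon remote from the hydroxymethyl group; the aluminium alkoxide chelates the epoxide oxygen and a second alane delivers the sp2 group to C7 with inversion, which sets the anti C7/C8 pair and forms C7–C11.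

Step 7
Reactants: 9 (2R,3R,5E)-3-ethenyl-6-iodo-7-(PMBO)hept-5-ene-1,2-diol
Product: 10 (2R,3R,5E)-3-ethenyl-2-hydroxy-6-iodo-7-(PMBO)hept-5-en-1-yl pivalate
Conditions: PivCl, pyridine, CH2Cl2, −20 to 0 °C
Reagents that add atoms: pivaloyl chloride, CC(C)(C)C(=O)Cl
Why: Selective acylation; the bulky acid chloride reacts at the primary C9 hydroxyl and leaves the hindered secondary C8 hydroxyl free.

Step 8
Reactants: 10 (2R,3R,5E)-3-ethenyl-2-hydroxy-6-iodo-7-(PMBO)hept-5-en-1-yl pivalate
Product: 12 (2R,3R,5E)-2-hydroxy-3-(2-hydroxyethyl)-6-iodo-7-(PMBO)hept-5-en-1-yl pivalate, via bis-boryl adduct 11 (not isolated)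
Conditions: 9-BBN (2.5 equiv), THF, 0 °C to rt; then NaBO3·4H2O, H2O, rt
Reagents that add atoms: sodium perborate, [Na+].[Na+].O[B-]1(O)OO[B-](O)(O)OO1
Why: Hydroboration–oxidation; 9-BBN adds anti-Markovnikov to the monosubstituted vinyl group only (the trisubstituted iodoalkene is inert), and perborate oxidises the C–B bond without disturbing the pivalate, giving the C12 alcohol.

Step 9
Reactants: 12 (2R,3R,5E)-2-hydroxy-3-(2-hydroxyethyl)-6-iodo-7-(PMBO)hept-5-en-1-yl pivalate
Product: 13 (2R,3R,5E)-2-(TBSO)-3-[2-(TBSO)ethyl]-6-iodo-7-(PMBO)hept-5-en-1-yl pivalate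
Conditions: TBSOTf (2.4 equiv), 2,6-lutidine, CH2Cl2, −78 to 0 °C
Reagents that add atoms: tert-butyldimethylsilyl trifluoromethanesulfonate, CC(C)(C)[Si](C)(C)OS(=O)(=O)C(F)(F)F
Why: Silylation; the silyl triflate protects the primary C12 and the hindered secondary C8 hydroxyl in one operation.

Step 10
Reactants: 13 (2R,3R,5E)-2-(TBSO)-3-[2-(TBSO)ethyl]-6-iodo-7-(PMBO)hept-5-en-1-yl pivalate
Product: 14 (2R,3R,5E)-2-(TBSO)-3-[2-(TBSO)ethyl]-6-iodo-7-(PMBO)hept-5-en-1-ol
Conditions: i-Bu2AlH, CH2Cl2, −78 °C; aq. KNaC4H4O6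
Reagents that add atoms: none
Why: Reductive ester cleavage; the hydride removes the pivalate at low temperature while silyl ethers, PMB ether and vinyl iodide are inert.

Step 11
Reactants: 14 (2R,3R,5E)-2-(TBSO)-3-[2-(TBSO)ethyl]-6-iodo-7-(PMBO)hept-5-en-1-ol; 15 triethyl phosphonoacetate
Product: 17 ethyl (4S,5R,7E)-4-(TBSO)-5-[2-(TBSO)ethyl]-2-(diethoxyphosphoryl)-8-iodo-9-(PMBO)non-7-enoate, via triflate 16 (not isolated)
Conditions: Tf2O, 2,6-lutidine, CH2Cl2, −78 °C; then 15 (3 equiv), NaH, THF–DMF, 0 °C to rt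
Reagents that add atoms: none
Why: SN2 alkylation of the sodium phosphonoacetate carbanion forms C9–C10; the triflate makes up for the slow displacement at a β-branched, β-silyloxy primary carbon and excess carbanion suppresses dialkylation. The product is a pair of C10 epimers, which is of no consequence.

Step 12
Reactants: 17 ethyl (4S,5R,7E)-4-(TBSO)-5-[2-(TBSO)ethyl]-2-(diethoxyphosphoryl)-8-iodo-9-(PMBO)non-7-enoate; 18 prop-2-enal
Product: 19 ethyl (2E)-2-[(2S,3R,5E)-2-(TBSO)-3-[2-(TBSO)ethyl]-6-iodo-7-(PMBO)hept-5-en-1-yl]penta-2,4-dienoate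
Conditions: NaH, THF, 0 °C; then acrolein, −78 to 0 °C
Reagents that add atoms: none
Why: Horner–Wadsworth–Emmons olefination; α-substituted phosphonoacetates give the enoate with the ester trans to the aldehyde substituent, which places C9 and C2 cis across C1=C10, and low temperature favours 1,2-addition to acrolein.

Step 13
Reactants: 19 ethyl (2E)-2-[(2S,3R,5E)-2-(TBSO)-3-[2-(TBSO)ethyl]-6-iodo-7-(PMBO)hept-5-en-1-yl]penta-2,4-dienoate
Product: 20 (2E)-2-[(2S,3R,5E)-2-(TBSO)-3-[2-(TBSO)ethyl]-6-iodo-7-(PMBO)hept-5-en-1-yl]penta-2,4-dien-1-ol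
Conditions: i-Bu2AlH, CH2Cl2, −78 °C; aq. KNaC4H4O6
Reagents that add atoms: none
Why: 1,2-Reduction of the conjugated ester to the C14 allylic alcohol; the diene geometry is not affected.

Step 14
Reactants: 20 (2E)-2-[(2S,3R,5E)-2-(TBSO)-3-[2-(TBSO)ethyl]-6-iodo-7-(PMBO)hept-5-en-1-yl]penta-2,4-dien-1-ol
Product: 21 tert-butyl{[(2E)-2-[(2S,3R,5E)-2-(TBSO)-3-[2-(TBSO)ethyl]-6-iodo-7-(PMBO)hept-5-en-1-yl]penta-2,4-dien-1-yl]oxy}diphenylsilane
Conditions: TBDPSCl, imidazole, DMF, rt
Reagents that add atoms: tert-butyl(chloro)diphenylsilane, CC(C)(C)[Si](Cl)(c1ccccc1)c1ccccc1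
Why: Silylation of the only free hydroxyl; the acid-stable TBDPS group lets the two TBS ethers be removed later without exposing C14.

Step 15
Reactants: 21 tert-butyl{[(2E)-2-[(2S,3R,5E)-2-(TBSO)-3-[2-(TBSO)ethyl]-6-iodo-7-(PMBO)hept-5-en-1-yl]penta-2,4-dien-1-yl]oxy}diphenylsilane
Product: 23 (1E,5Z,8R,9S)-9-(TBSO)-8-[2-(TBSO)ethyl]-1-(TBDPSO-methyl)-5-(PMBO-methyl)cyclodeca-1,5-diene, via alkylborane 22 (not isolated)
Conditions: 9-BBN (1.5 equiv), THF, 0 °C to rt; then slow addition to PdCl2(dppf) (20 mol %), AsPh3 (40 mol %), Cs2CO3, DMF–THF–H2O, 50 °C, final 1 mM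
Reagents that add atoms: none
Why: 9-BBN adds across the terminal C2=C3 bond of the diene with boron on C3, the monosubstituted alkene being far more reactive than the trisubstituted C1=C10 alkene or the iodoalkene. The C4–I bond then adds oxidatively to zerovalent palladium with retention, the base-activated borate transfers its primary alkyl group, and reductive elimination from an eleven-membered palladacycle forms C3–C4. The closest known reaction type is the intramolecular B-alkyl Suzuki–Miyaura macrocyclisation, here at the small end of its ring-size range. The ten-membered carbocycle closes by C(sp3)–C(sp2) reductive elimination with both alkenes already in the chain. No stereocenter is formed; C7 and C8 are spectators, the E vinyl iodide becomes the ring-trans C4=C5 alkene by retention, and the ring-cis C1=C10 alkene comes unchanged from step 12. Chemoselective hydroboration is secured by the saturated C7 side chain and the substitution of the other alkenes. Cyclisation over oligomerisation is secured by slow addition at high dilution. Coupling over β-hydride elimination is favoured by the wide-bite-angle dppf ligand with AsPh3.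

Step 16
Reactants: 23 (1E,5Z,8R,9S)-9-(TBSO)-8-[2-(TBSO)ethyl]-1-(TBDPSO-methyl)-5-(PMBO-methyl)cyclodeca-1,5-diene
Product: 24 (1S,3E,7Z,10R)-3-(TBDPSO-methyl)-10-(2-hydroxyethyl)-7-(PMBO-methyl)cyclodeca-3,7-dien-1-ol
Conditions: CSA (0.3 equiv), MeOH–CH2Cl2, 0 °C to rt
Reagents that add atoms: none
Why: Acid-catalysed methanolysis of silyl ethers; TBS ethers cleave far faster than the TBDPS ether under acid, and the mild acid at low temperature should not trigger transannular reaction of the allylically oxygenated diene.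

Step 17
Reactants: 24 (1S,3E,7Z,10R)-3-(TBDPSO-methyl)-10-(2-hydroxyethyl)-7-(PMBO-methyl)cyclodeca-3,7-dien-1-ol
Product: 26 (3aR,5Z,9E,11aS)-10-(TBDPSO-methyl)-6-(PMBO-methyl)-3a,4,7,8,11,11a-hexahydrocyclodeca[b]furan-2(3H)-one, via lactol 25 (not isolated)
Conditions: TEMPO (0.2 equiv), PhI(OAc)2 (3 equiv), CH2Cl2, rt
Reagents that add atoms: none
Why: Oxoammonium-mediated oxidative lactonisation; the primary C12 alcohol is oxidised to the aldehyde, which closes on the C8 hydroxyl to the lactol and is oxidised again, while the secondary alcohol reacts much more slowly. The trans ring fusion follows from the C7/C8 configuration.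

Step 18
Reactants: 26 (3aR,5Z,9E,11aS)-10-(TBDPSO-methyl)-6-(PMBO-methyl)-3a,4,7,8,11,11a-hexahydrocyclodeca[b]furan-2(3H)-one
Product: 29 (3aR,5Z,9E,11aS)-10-(TBDPSO-methyl)-6-(PMBO-methyl)-3-methylidene-3a,4,7,8,11,11a-hexahydrocyclodeca[b]furan-2(3H)-one, via Mannich base 27 (not isolated), via ammonium iodide 28 (not isolated)
Conditions: LiN(iPr)2, THF, −78 °C; Me2N=CH2+ I−, −78 °C to rt; then MeI, MeOH, rt; then aq. NaHCO3–CH2Cl2, rt
Reagents that add atoms: N,N-dimethylmethyleneiminium iodide, C=[N+](C)C.[I-]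
Why: Eschenmoser methylenation; the lactone enolate is aminomethylated at C11, the amine is quaternised, and E1cB loss of trimethylamine gives the exocyclic C11=C13 alkene. The new C11 center is destroyed, so its configuration does not matter.

Step 19
Reactants: 29 (3aR,5Z,9E,11aS)-10-(TBDPSO-methyl)-6-(PMBO-methyl)-3-methylidene-3a,4,7,8,11,11a-hexahydrocyclodeca[b]furan-2(3H)-one
Product: 30 (3aR,5Z,9E,11aS)-10-(TBDPSO-methyl)-6-(hydroxymethyl)-3-methylidene-3a,4,7,8,11,11a-hexahydrocyclodeca[b]furan-2(3H)-one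
Conditions: DDQ (1.2 equiv), CH2Cl2–pH 7 buffer, 0 °C
Reagents that add atoms: none
Why: Oxidative PMB ether cleavage; DDQ abstracts the benzylic hydride of the electron-rich ether and water hydrolyses the oxocarbenium ion, freeing the C15 alcohol while the silyl ether and the alkenes stay intact.

Step 20
Reactants: 31 2-hydroxy-2-methylpropanoic acid
Product: 33 2-methyl-2-(TESO)propanoic acid, via silyl ester 32 (not isolated)
Conditions: Et3SiOTf (2.2 equiv), 2,6-lutidine, CH2Cl2, 0 °C; then THF–H2O, K2CO3 (cat.), 0 °C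
Reagents that add atoms: triethylsilyl trifluoromethanesulfonate, CC[Si](CC)(CC)OS(=O)(=O)C(F)(F)F
Why: Silylation of both the tertiary hydroxyl and the acid, followed by selective hydrolysis of the much more labile silyl ester; this masks the hydroxyl so that the acid cannot self-condense in the coupling.

Step 21
Reactants: 30 (3aR,5Z,9E,11aS)-10-(TBDPSO-methyl)-6-(hydroxymethyl)-3-methylidene-3a,4,7,8,11,11a-hexahydrocyclodeca[b]furan-2(3H)-one; 33 2-methyl-2-(TESO)propanoic acid
Product: 34 [(3aR,5Z,9E,11aS)-10-(TBDPSO-methyl)-3-methylidene-2-oxo-2,3,3a,4,7,8,11,11a-octahydrocyclodeca[b]furan-6-yl]methyl 2-methyl-2-(TESO)propanoate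
Conditions: EDC·HCl, DMAP, CH2Cl2, 0 °C to rt
Reagents that add atoms: none
Why: Steglich esterification; carbodiimide activation and DMAP acyl transfer acylate the only free hydroxyl (C15) under conditions that leave the α-methylene lactone alone.

Step 22
Reactants: 34 [(3aR,5Z,9E,11aS)-10-(TBDPSO-methyl)-3-methylidene-2-oxo-2,3,3a,4,7,8,11,11a-octahydrocyclodeca[b]furan-6-yl]methyl 2-methyl-2-(TESO)propanoate
Product: 35 [(3aR,5Z,9E,11aS)-10-(hydroxymethyl)-3-methylidene-2-oxo-2,3,3a,4,7,8,11,11a-octahydrocyclodeca[b]furan-6-yl]methyl 2-hydroxy-2-methylpropanoate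
Conditions: HF·pyridine, pyridine, THF, 0 °C to rt
Reagents that add atoms: none
Why: Fluoride-mediated desilylation; buffered HF cleaves the TBDPS and TES ethers without a basic medium, so neither acyl transfer nor conjugate addition to the methylene lactone should occur.

## Compound list

1 | prop-2-yn-1-ol | C#CCO | starting material
2 | 1-methoxy-4-[(prop-2-yn-1-yloxy)methyl]benzene | C#CCOCc1ccc(OC)cc1 | intermediate
3 | (2Z)-but-2-ene-1,4-diol | OC/C=C\CO | starting material
4 | (2Z)-4-chlorobut-2-en-1-ol | OC/C=C\CCl | intermediate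
5 | (2Z)-7-(PMBO)hept-2-en-5-yn-1-ol | OC/C=C\CC#CCOCc1ccc(OC)cc1 | intermediate
6 | (2Z,5E)-7-(PMBO)-6-(tributylstannyl)hepta-2,5-dien-1-ol | OC/C=C\C/C=C(/[Sn](CCCC)(CCCC)CCCC)COCc1ccc(OC)cc1 | intermediate
7 | (2Z,5E)-6-iodo-7-(PMBO)hepta-2,5-dien-1-ol | OC/C=C\C/C=C(/I)COCc1ccc(OC)cc1 | intermediate
8 | [(2S,3R)-3-[(2E)-3-iodo-4-(PMBO)but-2-en-1-yl]oxiran-2-yl]methanol | OC[C@@H]1O[C@@H]1C/C=C(/I)COCc2ccc(OC)cc2 | intermediate
9 | (2R,3R,5E)-3-ethenyl-6-iodo-7-(PMBO)hept-5-ene-1,2-diol | OC[C@H](O)[C@@H](C=C)C/C=C(/I)COCc1ccc(OC)cc1 | intermediate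
10 | (2R,3R,5E)-3-ethenyl-2-hydroxy-6-iodo-7-(PMBO)hept-5-en-1-yl pivalate | CC(C)(C)C(=O)OC[C@H](O)[C@@H](C=C)C/C=C(/I)COCc1ccc(OC)cc1 | intermediate
11 | (2R,3S,5E)-2-(9-BBN-yloxy)-3-[2-(9-BBN-yl)ethyl]-6-iodo-7-(PMBO)hept-5-en-1-yl pivalate | CC(C)(C)C(=O)OC[C@H](OB1C2CCCC1CCC2)[C@@H](CCB3C4CCCC3CCC4)C/C=C(/I)COCc5ccc(OC)cc5 | intermediate
12 | (2R,3R,5E)-2-hydroxy-3-(2-hydroxyethyl)-6-iodo-7-(PMBO)hept-5-en-1-yl pivalate | CC(C)(C)C(=O)OC[C@H](O)[C@@H](CCO)C/C=C(/I)COCc1ccc(OC)cc1 | intermediate
13 | (2R,3R,5E)-2-(TBSO)-3-[2-(TBSO)ethyl]-6-iodo-7-(PMBO)hept-5-en-1-yl pivalate | CC(C)(C)C(=O)OC[C@H](O[Si](C)(C)C(C)(C)C)[C@@H](CCO[Si](C)(C)C(C)(C)C)C/C=C(/I)COCc1ccc(OC)cc1 | intermediate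
14 | (2R,3R,5E)-2-(TBSO)-3-[2-(TBSO)ethyl]-6-iodo-7-(PMBO)hept-5-en-1-ol | OC[C@H](O[Si](C)(C)C(C)(C)C)[C@@H](CCO[Si](C)(C)C(C)(C)C)C/C=C(/I)COCc1ccc(OC)cc1 | intermediate
15 | triethyl phosphonoacetate | CCOC(=O)CP(=O)(OCC)OCC | starting material
16 | (2R,3R,5E)-2-(TBSO)-3-[2-(TBSO)ethyl]-6-iodo-7-(PMBO)hept-5-en-1-yl trifluoromethanesulfonate | FC(F)(F)S(=O)(=O)OC[C@H](O[Si](C)(C)C(C)(C)C)[C@@H](CCO[Si](C)(C)C(C)(C)C)C/C=C(/I)COCc1ccc(OC)cc1 | intermediate
17 | ethyl (4S,5R,7E)-4-(TBSO)-5-[2-(TBSO)ethyl]-2-(diethoxyphosphoryl)-8-iodo-9-(PMBO)non-7-enoate (both C2 epimers) | CCOC(=O)C(C[C@H](O[Si](C)(C)C(C)(C)C)[C@@H](CCO[Si](C)(C)C(C)(C)C)C/C=C(/I)COCc1ccc(OC)cc1)P(=O)(OCC)OCC | intermediate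
18 | prop-2-enal (acrolein) | C=CC=O | starting material
19 | ethyl (2E)-2-[(2S,3R,5E)-2-(TBSO)-3-[2-(TBSO)ethyl]-6-iodo-7-(PMBO)hept-5-en-1-yl]penta-2,4-dienoate | C=C/C=C(C(=O)OCC)\C[C@H](O[Si](C)(C)C(C)(C)C)[C@@H](CCO[Si](C)(C)C(C)(C)C)C/C=C(/I)COCc1ccc(OC)cc1 | intermediate
20 | (2E)-2-[(2S,3R,5E)-2-(TBSO)-3-[2-(TBSO)ethyl]-6-iodo-7-(PMBO)hept-5-en-1-yl]penta-2,4-dien-1-ol | C=C/C=C(CO)\C[C@H](O[Si](C)(C)C(C)(C)C)[C@@H](CCO[Si](C)(C)C(C)(C)C)C/C=C(/I)COCc1ccc(OC)cc1 | intermediate
21 | tert-butyl{[(2E)-2-[(2S,3R,5E)-2-(TBSO)-3-[2-(TBSO)ethyl]-6-iodo-7-(PMBO)hept-5-en-1-yl]penta-2,4-dien-1-yl]oxy}diphenylsilane | C=C/C=C(CO[Si](c1ccccc1)(c1ccccc1)C(C)(C)C)\C[C@H](O[Si](C)(C)C(C)(C)C)[C@@H](CCO[Si](C)(C)C(C)(C)C)C/C=C(/I)COCc1ccc(OC)cc1 | intermediate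
22 | 9-[(3E,6S,7R,9E)-6-(TBSO)-7-[2-(TBSO)ethyl]-4-(TBDPSO-methyl)-10-iodo-11-(PMBO)undeca-3,9-dien-1-yl]-9-borabicyclo[3.3.1]nonane | B1(CC/C=C(CO[Si](c2ccccc2)(c3ccccc3)C(C)(C)C)\C[C@H](O[Si](C)(C)C(C)(C)C)[C@@H](CCO[Si](C)(C)C(C)(C)C)C/C=C(/I)COCc4ccc(OC)cc4)C5CCCC1CCC5 | intermediate
23 | (1E,5Z,8R,9S)-9-(TBSO)-8-[2-(TBSO)ethyl]-1-(TBDPSO-methyl)-5-(PMBO-methyl)cyclodeca-1,5-diene | CC(C)(C)[Si](C)(C)O[C@H]1C/C(CO[Si](c2ccccc2)(c2ccccc2)C(C)(C)C)=C\CC/C(COCc2ccc(OC)cc2)=C/C[C@@H]1CCO[Si](C)(C)C(C)(C)C | intermediate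
24 | (1S,3E,7Z,10R)-3-(TBDPSO-methyl)-10-(2-hydroxyethyl)-7-(PMBO-methyl)cyclodeca-3,7-dien-1-ol | O[C@H]1C/C(CO[Si](c2ccccc2)(c2ccccc2)C(C)(C)C)=C\CC/C(COCc2ccc(OC)cc2)=C/C[C@@H]1CCO | intermediate
25 | (3aR,5Z,9E,11aS)-10-(TBDPSO-methyl)-6-(PMBO-methyl)-2,3,3a,4,7,8,11,11a-octahydrocyclodeca[b]furan-2-ol (both C2 epimers) | OC1O[C@H]2C/C(CO[Si](c3ccccc3)(c3ccccc3)C(C)(C)C)=C\CC/C(COCc3ccc(OC)cc3)=C/C[C@@H]2C1 | intermediate
26 | (3aR,5Z,9E,11aS)-10-(TBDPSO-methyl)-6-(PMBO-methyl)-3a,4,7,8,11,11a-hexahydrocyclodeca[b]furan-2(3H)-one | O=C1O[C@H]2C/C(CO[Si](c3ccccc3)(c3ccccc3)C(C)(C)C)=C\CC/C(COCc3ccc(OC)cc3)=C/C[C@@H]2C1 | intermediate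
27 | (3aR,5Z,9E,11aS)-3-[(dimethylamino)methyl]-10-(TBDPSO-methyl)-6-(PMBO-methyl)-3a,4,7,8,11,11a-hexahydrocyclodeca[b]furan-2(3H)-one (C3 epimers) | CN(C)CC1C(=O)O[C@H]2C/C(CO[Si](c3ccccc3)(c3ccccc3)C(C)(C)C)=C\CC/C(COCc3ccc(OC)cc3)=C/C[C@H]12 | intermediate
28 | N,N,N-trimethyl-1-[(3aR,5Z,9E,11aS)-10-(TBDPSO-methyl)-6-(PMBO-methyl)-2-oxo-2,3,3a,4,7,8,11,11a-octahydrocyclodeca[b]furan-3-yl]methanaminium iodide | C[N+](C)(C)CC1C(=O)O[C@H]2C/C(CO[Si](c3ccccc3)(c3ccccc3)C(C)(C)C)=C\CC/C(COCc3ccc(OC)cc3)=C/C[C@H]12.[I-] | intermediate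
29 | (3aR,5Z,9E,11aS)-10-(TBDPSO-methyl)-6-(PMBO-methyl)-3-methylidene-3a,4,7,8,11,11a-hexahydrocyclodeca[b]furan-2(3H)-one | C=C1C(=O)O[C@H]2C/C(CO[Si](c3ccccc3)(c3ccccc3)C(C)(C)C)=C\CC/C(COCc3ccc(OC)cc3)=C/C[C@H]12 | intermediate
30 | (3aR,5Z,9E,11aS)-10-(TBDPSO-methyl)-6-(hydroxymethyl)-3-methylidene-3a,4,7,8,11,11a-hexahydrocyclodeca[b]furan-2(3H)-one | C=C1C(=O)O[C@H]2C/C(CO[Si](c3ccccc3)(c3ccccc3)C(C)(C)C)=C\CC/C(CO)=C/C[C@H]12 | intermediate
31 | 2-hydroxy-2-methylpropanoic acid | CC(C)(O)C(=O)O | starting material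
32 | triethylsilyl 2-methyl-2-(TESO)propanoate | CC[Si](CC)(CC)OC(=O)C(C)(C)O[Si](CC)(CC)CC | intermediate
33 | 2-methyl-2-(TESO)propanoic acid | CC[Si](CC)(CC)OC(C)(C)C(=O)O | intermediate
34 | [(3aR,5Z,9E,11aS)-10-(TBDPSO-methyl)-3-methylidene-2-oxo-2,3,3a,4,7,8,11,11a-octahydrocyclodeca[b]furan-6-yl]methyl 2-methyl-2-(TESO)propanoate | C=C1C(=O)O[C@H]2C/C(CO[Si](c3ccccc3)(c3ccccc3)C(C)(C)C)=C\CC/C(COC(=O)C(C)(C)O[Si](CC)(CC)CC)=C/C[C@H]12 | intermediate
35 | [(3aR,5Z,9E,11aS)-10-(hydroxymethyl)-3-methylidene-2-oxo-2,3,3a,4,7,8,11,11a-octahydrocyclodeca[b]furan-6-yl]methyl 2-hydroxy-2-methylpropanoate | C=C1C(=O)O[C@H]2C/C(CO)=C\CC/C(COC(=O)C(C)(C)O)=C/C[C@H]12 | target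

## Step count and least certain steps

Total step count: 22 (21 in the main sequence plus the preparation of acid 33). Longest linear sequence: 20 steps, from 3 (or equally from 1) through steps 2 or 1, 3–19, 21 and 22.

**Step 15 (key step).** The most likely failure is oligomerisation or protodeboronation of alkylborane 22, because closing a ten-membered ring through an eleven-membered palladacycle is slow and bimolecular coupling or loss of boron can overtake it. β-Hydride elimination of the alkylpalladium intermediate is the second risk. The fallback keeps the C3–C4 bond but makes it intermolecularly and closes the ring at C1=C10. It sets out from phosphonate 17. Acrolein diethyl acetal is hydroborated with 9-BBN to 9-(3,3-diethoxypropyl)-9-borabicyclo[3.3.1]nonane F1, which is coupled with the vinyl iodide of 17 (PdCl2(dppf), AsPh3, Cs2CO3, DMF–H2O, rt) to the acetal phosphonate F2. Mild acid hydrolysis (PPTS, acetone–H2O) gives the aldehyde phosphonate F3. Intramolecular Horner–Wadsworth–Emmons reaction (LiCl, DBU, MeCN, high dilution) gives the ten-membered enoate F4. Reduction with i-Bu2AlH to the cyclic allylic alcohol F5 and silylation with TBDPSCl return to 23.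

**Step 6.** The vinyl group may be delivered to C8 instead of C7, or an ethyl group or chloride may be transferred instead of vinyl, because the selectivity rests on chelation of a mixed alane and alkenylalanes are less documented in this opening than alkyl- and alkynylalanes. The fallback uses the better documented alkynylalane and sets out from 8. Et2AlC≡CSiMe3 (from Me3SiC≡CLi and Et2AlCl) opens the epoxide at C7 to the silylalkynyl diol F6. K2CO3 in MeOH gives the ethynyl diol F7. Hydroboration of the terminal alkyne with dicyclohexylborane gives the alkenylborane F8, and protonolysis with acetic acid converts it into the vinyl diol 9, where the route is rejoined.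

**Step 5.** Z-allylic alcohols are the slowest and least selective substrate class for the titanium–tartrate catalyst, because the cis substituent crowds the loaded complex. Incomplete enantioselectivity and slow turnover are the likely problems. The fallback secures enantiopurity by classical enrichment. It sets out from scalemic 8, which is acylated with 3,5-dinitrobenzoyl chloride to the 3,5-dinitrobenzoate F9. This is recrystallised to enantiopurity and cleaved with K2CO3 in MeOH, returning to 8.

**Step 11.** Displacement at the β-branched, β-silyloxy primary carbon by a stabilised carbanion may be too slow, so that triflate 16 decomposes or is O-alkylated. The fallback uses a stronger carbon nucleophile and makes the alkene by aldol condensation, which also bypasses step 12. It sets out from 14 through triflate 16. The lithium enolate of tert-butyl acetate (LiN(iPr)2, THF, −78 °C) gives the tert-butyl ester F10. Its enolate adds to acrolein to give the aldol adduct F11. Mesylation (MsCl, Et3N) gives the mesylate F12, and DBU-induced E1cB elimination gives the tert-butyl dienoate F13. Reduction with i-Bu2AlH returns to 20.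

## Further compounds

F1 | step 15 | 9-(3,3-diethoxypropyl)-9-borabicyclo[3.3.1]nonane | CCOC(CCB1C2CCCC1CCC2)OCC
F2 | step 15 | ethyl (4S,5R,7Z)-4-(TBSO)-5-[2-(TBSO)ethyl]-2-(diethoxyphosphoryl)-11,11-diethoxy-8-(PMBO-methyl)undec-7-enoate | CCOC(=O)C(C[C@H](O[Si](C)(C)C(C)(C)C)[C@@H](CCO[Si](C)(C)C(C)(C)C)C/C=C(/CCC(OCC)OCC)COCc1ccc(OC)cc1)P(=O)(OCC)OCC
F3 | step 15 | ethyl (4S,5R,7Z)-4-(TBSO)-5-[2-(TBSO)ethyl]-2-(diethoxyphosphoryl)-8-(PMBO-methyl)-11-oxoundec-7-enoate | CCOC(=O)C(C[C@H](O[Si](C)(C)C(C)(C)C)[C@@H](CCO[Si](C)(C)C(C)(C)C)C/C=C(/CCC=O)COCc1ccc(OC)cc1)P(=O)(OCC)OCC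
F4 | step 15 | ethyl (1E,5Z,8R,9S)-9-(TBSO)-8-[2-(TBSO)ethyl]-5-(PMBO-methyl)cyclodeca-1,5-diene-1-carboxylate | CC(C)(C)[Si](C)(C)O[C@H]1C/C(C(=O)OCC)=C\CC/C(COCc2ccc(OC)cc2)=C/C[C@@H]1CCO[Si](C)(C)C(C)(C)C
F5 | step 15 | [(1E,5Z,8R,9S)-9-(TBSO)-8-[2-(TBSO)ethyl]-5-(PMBO-methyl)cyclodeca-1,5-dien-1-yl]methanol | CC(C)(C)[Si](C)(C)O[C@H]1C/C(CO)=C\CC/C(COCc2ccc(OC)cc2)=C/C[C@@H]1CCO[Si](C)(C)C(C)(C)C
F6 | step 6 | (2R,3R,5E)-6-iodo-7-(PMBO)-3-[(trimethylsilyl)ethynyl]hept-5-ene-1,2-diol | OC[C@H](O)[C@@H](C#C[Si](C)(C)C)C/C=C(/I)COCc1ccc(OC)cc1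
F7 | step 6 | (2R,3R,5E)-3-ethynyl-6-iodo-7-(PMBO)hept-5-ene-1,2-diol | OC[C@H](O)[C@@H](C#C)C/C=C(/I)COCc1ccc(OC)cc1
F8 | step 6 | (E)-alkenyl(dicyclohexyl)borane of F7 with both hydroxyls as dicyclohexylborinates | C1CCCCC1B(C1CCCCC1)OC[C@H](OB(C1CCCCC1)C1CCCCC1)[C@@H](/C=C/B(C1CCCCC1)C1CCCCC1)C/C=C(/I)COCc1ccc(OC)cc1
F9 | step 5 | [(2S,3R)-3-[(2E)-3-iodo-4-(PMBO)but-2-en-1-yl]oxiran-2-yl]methyl 3,5-dinitrobenzoate | O=C(OC[C@@H]1O[C@@H]1C/C=C(/I)COCc2ccc(OC)cc2)c3cc([N+](=O)[O-])cc([N+](=O)[O-])c3
F10 | step 11 | tert-butyl (4S,5R,7E)-4-(TBSO)-5-[2-(TBSO)ethyl]-8-iodo-9-(PMBO)non-7-enoate | CC(C)(C)OC(=O)CC[C@H](O[Si](C)(C)C(C)(C)C)[C@@H](CCO[Si](C)(C)C(C)(C)C)C/C=C(/I)COCc1ccc(OC)cc1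
F11 | step 11 | tert-butyl (4S,5R,7E)-4-(TBSO)-5-[2-(TBSO)ethyl]-2-(1-hydroxyprop-2-en-1-yl)-8-iodo-9-(PMBO)non-7-enoate (diastereomer mixture) | CC(C)(C)OC(=O)C(C[C@H](O[Si](C)(C)C(C)(C)C)[C@@H](CCO[Si](C)(C)C(C)(C)C)C/C=C(/I)COCc1ccc(OC)cc1)C(O)C=C
F12 | step 11 | methanesulfonate of F11 | CC(C)(C)OC(=O)C(C[C@H](O[Si](C)(C)C(C)(C)C)[C@@H](CCO[Si](C)(C)C(C)(C)C)C/C=C(/I)COCc1ccc(OC)cc1)C(OS(C)(=O)=O)C=C
F13 | step 11 | tert-butyl (2E)-2-[(2S,3R,5E)-2-(TBSO)-3-[2-(TBSO)ethyl]-6-iodo-7-(PMBO)hept-5-en-1-yl]penta-2,4-dienoate | C=C/C=C(C(=O)OC(C)(C)C)\C[C@H](O[Si](C)(C)C(C)(C)C)[C@@H](CCO[Si](C)(C)C(C)(C)C)C/C=C(/I)COCc1ccc(OC)cc1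
A1 | alternative 1 | open-chain precursor: C6 diethyl phosphate, ring-trans C4=C5 with C15 OTBDPS, C14 methyl enoate with C9 and C2 cis, C8 OTBS, C7=C11 allylsilane with C12 OTBS and C13 SiMe3 (allylsilane geometry left open) | CCOP(=O)(OCC)OC/C=C(CO[Si](c1ccccc1)(c1ccccc1)C(C)(C)C)/CC/C=C(C(=O)OC)\C[C@H](O[Si](C)(C)C(C)(C)C)C=C(CO[Si](C)(C)C(C)(C)C)C[Si](C)(C)C
A2 | alternative 1 | methyl (1E,5Z,8R,9S)-9-(TBSO)-8-[3-(TBSO)prop-1-en-2-yl]-5-(TBDPSO-methyl)cyclodeca-1,5-diene-1-carboxylate | CC(C)(C)[Si](C)(C)O[C@H]1C/C(C(=O)OC)=C\CC/C(CO[Si](c2ccccc2)(c2ccccc2)C(C)(C)C)=C/C[C@@H]1C(=C)CO[Si](C)(C)C(C)(C)C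
A3 | alternative 2 | cis-1,2-dialkenylcyclohexanol (ring C5–C10): C5 hydroxyl and 3-(TBDPSO)prop-1-en-2-yl, C10 vinyl cis and CH2OPMB trans to the C5 alkenyl group, C7 3-(TBSO)prop-1-en-2-yl, C8 OTBS, C7 and C8 as in the target | O[C@]1(C(=C)CO[Si](c2ccccc2)(c2ccccc2)C(C)(C)C)C[C@H](C(=C)CO[Si](C)(C)C(C)(C)C)[C@@H](O[Si](C)(C)C(C)(C)C)C[C@]1(C=C)COCc3ccc(OC)cc3
A4 | alternative 2 | cyclodeca-1(10),4-dien-5-yl trifluoromethanesulfonate with C8 OTBS, C14 OPMB, C15 OTBDPS and a C7 3-(TBSO)prop-1-en-2-yl group, ring-cis C1=C10 and ring-trans C4=C5 | CC(C)(C)[Si](C)(C)O[C@H]1C/C(COCc2ccc(OC)cc2)=C\CC/C(CO[Si](c2ccccc2)(c2ccccc2)C(C)(C)C)=C(OS(=O)(=O)C(F)(F)F)/C[C@@H]1C(=C)CO[Si](C)(C)C(C)(C)C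
A5 | alternative 3 | open-chain precursor: C1 aldehyde, ring-trans C4=C5 with C15 OPMB, C7 3-(TBSO)prop-1-en-2-yl, C8 OTBS, C10 diethyl phosphonoacetate (ethyl ester) | O=CCC/C(COCc1ccc(OC)cc1)=C/C[C@H](C(=C)CO[Si](C)(C)C(C)(C)C)[C@@H](O[Si](C)(C)C(C)(C)C)CC(C(=O)OCC)P(=O)(OCC)OCC
A6 | alternative 3 | ethyl (1E,5Z,8R,9S)-9-(TBSO)-8-[3-(TBSO)prop-1-en-2-yl]-5-(PMBO-methyl)cyclodeca-1,5-diene-1-carboxylate | CC(C)(C)[Si](C)(C)O[C@H]1C/C(C(=O)OCC)=C\CC/C(COCc2ccc(OC)cc2)=C/C[C@@H]1C(=C)CO[Si](C)(C)C(C)(C)C
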